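## Structural features

The target is a 3,3''-linked biflavonoid: a 5,7,4'-trihydroxyflavanone (rings A, C and B) bonded through C3 to C3'' of a 5,7,4'-trihydroxyflavone (rings A'', C'' and B''), i.e. a 2,3-dihydro-3,3''-biapigenin. Its only stereocentres, C2 and C3, are neighbours in ring C; (2S,3R) is the trans arrangement, with the ring B aryl group and the flavonyl group both equatorial. Both centres are fragile: C3–H is α to the C4 ketone and epimerises easily (trans is the stable form), and base can open ring C by retro-oxa-Michael loss of the C8a phenoxide, which erases C2. The six free phenols make the molecule air-sensitive in base. The real difficulty is the congested C3–C3'' bond between two carbons that each carry a carbonyl and an aryl-bearing neighbour, together with absolute control at C2 in a ring that can reopen. The two halves differ only in oxidation level at C2/C3, so any symmetrical construction has to be desymmetrised. The key step uses the fact that rings A and A'' are both acylphloroglucinols, each the folded form of an acyl triacetate chain whose acyl carbon is C4 or C4''. These two carbons are the ends of the four-carbon unit C4–C3–C3''–C4'', on which C2 and C2'' sit as aryl-bearing one-carbon branches.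

## Logic of the disconnections

16 to 15: the two O–CH2Ph bonds on rings B and B'' are cut. These are the only phenols that must be masked through the carbanion chemistry, so the protecting-group count falls to two. The forward step must be neutral and must spare the benzylic C2–O1 bond, the C4 ketone and both stereocentres.

15 to 14: the O1–C2 bond is cut. This removes ring C and both stereocentres and leads to an achiral compound. The forward closure must be catalyst-controlled at C2 and must outrun uncatalysed closure; C3 then follows by equilibration to trans.

14 to 12 (through 13): C4a–C5, C4a''–C5'' and O1''–C2'' are cut. Both A rings are folded triketides, and C2'' already carries an enol ether at the flavone oxidation level. Three rings disappear and the molecule becomes a linear C16 chain with two aryl branches. The forward step needs Claisen folding of both arms, pyranone closure only on the C2'' side, and survival of the benzylidene half.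

12 to 11: the two terminal β-keto ester units are masked as dioxinones. The free hexaketo diester cannot be stored or carried through C–C bond formation, whereas 11 can be purified. Unmasking must be neutral so that the enol ether and the enone survive.

11 to 8 plus two equivalents of 10: the C4–C4a and C4''–C4a'' bonds are cut. This is convergent and two-directional: 10 supplies each six-carbon arm, and 8 is a four-carbon bis-acyl donor with no enolisable hydrogen. The acyl groups of 8 are Weinreb amides because a diacid at this position would close to a cyclic anhydride on activation, and because the chelated adducts release the diketones only at the quench.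

10 to 9: the bond between the acetyl carbon and the side-chain carbon is cut. 9 is commercial but is only a four-carbon unit, so one acetate must be added before it can serve as the triketide.

8 to 7, then 7 to 5 plus 6: the O–CH3 bond and then the C3''–C2'' bond are cut. C2'' with its aryl group enters as an aroyl electrophile at the only enolisable position of 5, and O-methylation installs the leaving group for the later pyranone closure. The forward steps need C-acylation followed by O- rather than C-alkylation.

5 to 4, then 4 to 1 plus 2: the two amide C–N bonds and then the C2=C3 double bond are cut. The condensation places the benzylidene on one α-carbon only, which differentiates the two halves of the symmetrical four-carbon unit: one becomes the chalcone-level C2/C3, the other keeps the methylene that becomes C3''. The forward step must give the E isomer and stop after one condensation.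

## Other disconnections considered

Alternative 1: The cut is C3–C4 of ring C.
- Forward key step: the ring A aldehyde A1, 4,6-bis(benzyloxy)-2-({1-[4-(benzyloxy)phenyl]-3-[4-(benzyloxy)benzoyl]-4-[2,4-bis(benzyloxy)-6-(methoxymethoxy)phenyl]-4-oxobut-2-en-1-yl}oxy)benzaldehyde (racemic at the ether carbon), is treated with an aminoindanol-derived triazolium carbene precursor and a tertiary amine. The acyl-anion equivalent adds to C3 of the alkylidene diketone and gives the chromanone A2, (2S,3R)-5,7-bis(benzyloxy)-2-[4-(benzyloxy)phenyl]-3-{1-[4-(benzyloxy)phenyl]-3-[2,4-bis(benzyloxy)-6-(methoxymethoxy)phenyl]-1,3-dioxopropan-2-yl}chroman-4-one. The ether carbon is meant to equilibrate by reversible γ-deprotonation (dynamic kinetic resolution).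
- In its favour: intramolecular Stetter closure to chroman-4-ones is the best-developed asymmetric use of these carbenes. The stereo-defining event is an irreversible C–C bond formation on a substrate with no free phenol. The diketone side chain of A2 is the classical flavone precursor.
- Against it here: the donor is a doubly ortho-substituted, electron-rich benzaldehyde, and the acceptor carbon has a branched neighbour. The resolution needs C2 to racemise faster than ring closure without the double bond leaving conjugation or the aryloxide departing. A1 needs a hindered secondary benzylic aryl ether, a condensation with an unsymmetrical diaryl diketone, and three classes of phenol protection.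
- Comparison: structurally it buys all four oxygenated arenes preformed, whereas the chosen plan makes rings A and A'' from chains and needs two protecting groups. Mechanistically it is the better plan on one point: C2 and C3 are fixed in a C–C bond-forming step and not by a reversible O–C closure on a polyphenol. Neither key step has direct precedent. After A2 it needs acetal removal, cyclodehydration and hydrogenolysis of six ethers, and the approach to A1 is longer, so it is expected to be several steps longer than the chosen plan.

Alternative 2: The cuts are C2–C3, C2''–C3'' and both O1–C2 bonds.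
- Forward key step: the bis-ester A3, 1,4-bis{2,4-bis(benzyloxy)-6-[4-(benzyloxy)benzoyloxy]phenyl}butane-1,4-dione, undergoes a double O-to-C aroyl shift under a lithium amide base, and acid then closes both pyranones. The product is the symmetrical biflavone A4, 5,5'',7,7''-tetrakis(benzyloxy)-2,2''-bis[4-(benzyloxy)phenyl]-3,3''-bi(4H-chromen-4-one).
- In its favour: it uses the hidden twofold symmetry, every step to A4 is a classical reaction type, and the C3–C3'' bond is present from the first intermediate. On brevity and precedent up to A4 it is the better plan.
- Against it here: the target is not symmetrical. Going on from A4 needs an enantioselective conjugate reduction of only one of two identical, tetrasubstituted, shielded C2=C3 bonds, for which no dependable method exists; over-reduction and statistical mixtures are to be expected. The 1,4-diketone can close to a furan under the acidic cyclisation, and the second enolisation next to an existing enolate is difficult. A4 has no stereocentre, but rotation about C3–C3'' is likely to be hindered.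
- Comparison: structurally it postpones the oxidation-level difference to the end, whereas the chosen plan encodes it in the first step (benzylidene against aryl(methoxy)methylidene). Mechanistically its key step is far better founded than the chosen folding, but its stereochemical step is much weaker than an oxa-Michael closure. In step count to the key product it is shorter, but the remaining step is the unsolved one.

Alternative 3: The cut is O1–C2, the same bond as in the penultimate step of the chosen plan, but on a fully protected substrate.
- Forward key step: the chalcone A5, (E)-1-[2,4-bis(benzyloxy)-6-hydroxyphenyl]-3-[4-(benzyloxy)phenyl]-2-{5,7-bis(benzyloxy)-2-[4-(benzyloxy)phenyl]-4-oxo-4H-chromen-3-yl}prop-2-en-1-one, closes under a cinchona-derived thiourea to A6, the hexa-O-benzyl ether of the (2S,3R) target.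
- In its favour: there is one free phenol, no acidic para-hydroxyl to bind the catalyst, no spontaneous closure, and good solubility in non-polar solvents. On the stereo-defining step this substrate is better than 14 of the chosen plan.
- Against it here: A5 has to be assembled by conventional flavonoid chemistry from two separately protected phloroglucinol units. The hindered α-flavonyl ketone must be condensed with the aldehyde while the ortho phenol is masked, since the free phenol would close to the racemic chromanone under the basic condensation. Six benzyl ethers must be cleaved at the end.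
- Comparison: structure and final bond are the same as in the chosen plan, and the mechanism of the asymmetric step is identical. In step economy it is clearly longer, because the chosen plan creates both A rings and the flavone in one operation.

Key step: step 8

Remarks on the chemistry:
- A four-carbon dioxinone anion would extend an acyl group only to a 3,5-diketo ester. Each arm needs six carbons beyond C4 or C4'', so 9 is first acetylated to 10, which is used as its dianion.
- In the folding, the former ester carbon becomes C5 or the equivalent C8a of the new phloroglucinol ring; the bond is called C4a–C5 for convenience.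
- All exchangeable groups of 12 are methoxy groups (esters, enol ether), matched to the methoxide base and methanol solvent of step 8, so exchange is degenerate.
- The sense of induction of the cinchona thiourea on 14 is not known in advance. The pseudoenantiomer that delivers 15, quinidine- or quinine-derived, is identified by a test reaction.

## Route

Step 1
Reactants: 1 dimethyl succinate; 2 4-(benzyloxy)benzaldehyde
Product: 4 (2E)-2-{[4-(benzyloxy)phenyl]methylidene}butanedioic acid, via Stobbe half-ester 3 (not isolated)
Conditions: NaOMe (1.5 equiv), MeOH, reflux; then 2 M NaOH (aq), reflux; then HCl (aq), 0 °C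
Reagents that add atoms: sodium hydroxide, [Na+].[OH-]
Why: Stobbe condensation: the succinate enolate adds to the aldehyde, the aldolate lactonises and E1cB ring opening gives the half-ester 3 with the aryl group trans to the conjugated carbonyl (the thermodynamic E isomer). Aqueous hydroxide then saponifies the remaining ester in the same flask; the benzyl ether is inert.

Step 2
Reactants: 4 (2E)-2-{[4-(benzyloxy)phenyl]methylidene}butanedioic acid
Product: 5 (2E)-2-{[4-(benzyloxy)phenyl]methylidene}-N1,N4-dimethoxy-N1,N4-dimethylbutanediamide
Conditions: MeNH(OMe)·HCl (2.4 equiv), EDC·HCl (2.4 equiv), HOBt (0.2 equiv), N-methylmorpholine, CH2Cl2, 0 °C → rt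
Reagents that add atoms: N,O-dimethylhydroxylamine hydrochloride, CNOC.Cl
Why: Carbodiimide amide coupling (Weinreb amide formation); any cyclic anhydride formed on activation is opened by the amine and the second carboxyl then couples, so both paths converge on 5. The weak base limits migration of the double bond.

Step 3
Reactants: 5 (2E)-2-{[4-(benzyloxy)phenyl]methylidene}-N1,N4-dimethoxy-N1,N4-dimethylbutanediamide; 6 4-(benzyloxy)benzoyl chloride
Product: 7 (3E)-2-[4-(benzyloxy)benzoyl]-3-{[4-(benzyloxy)phenyl]methylidene}-N1,N4-dimethoxy-N1,N4-dimethylbutanediamide (racemic at C2)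
Conditions: LiN(SiMe3)2 (2.2 equiv), THF, −78 °C; then 6, −78 → −40 °C; NH4Cl (aq)
Reagents that add atoms: none
Why: Crossed Claisen-type C-acylation of an amide enolate: the methylene group is the only enolisable position of 5, and the second equivalent of base deprotonates the β-keto amide as it forms, which suppresses proton transfer and double acylation. The new methine centre is racemic and is removed in step 4.

Step 4
Reactants: 7 (3E)-2-[4-(benzyloxy)benzoyl]-3-{[4-(benzyloxy)phenyl]methylidene}-N1,N4-dimethoxy-N1,N4-dimethylbutanediamide
Product: 8 (2E)-2-{[4-(benzyloxy)phenyl]methylidene}-3-{[4-(benzyloxy)phenyl](methoxy)methylidene}-N1,N4-dimethoxy-N1,N4-dimethylbutanediamide (enol ether geometry not defined)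
Conditions: Me2SO4 (1.5 equiv), Cs2CO3 (1.5 equiv), DMF, 0 °C → rt
Reagents that add atoms: dimethyl sulfate, COS(=O)(=O)OC
Why: O-Alkylation of a β-dicarbonyl enolate: a hard methylating agent, the caesium counter-ion, a dipolar aprotic solvent and the fully substituted α-carbon all direct methylation to oxygen. The enol ether geometry is irrelevant because C2'' ends in an aromatic pyranone.

Step 5
Reactants: 9 2,2,6-trimethyl-4H-1,3-dioxin-4-one
Product: 10 2,2-dimethyl-6-(2-oxopropyl)-4H-1,3-dioxin-4-one
Conditions: LiN(SiMe3)2 (1.0 equiv), THF, −78 °C; then AcCl (0.5 equiv), −78 °C; NH4Cl (aq)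
Reagents that add atoms: acetyl chloride, CC(=O)Cl
Why: γ-Acylation of the lithium dienolate of a dioxinone (vinylogous Claisen condensation); half of the dienolate serves as base for the more acidic product, and the corresponding amount of 9 is recovered.

Step 6
Reactants: 8 (2E)-2-{[4-(benzyloxy)phenyl]methylidene}-3-{[4-(benzyloxy)phenyl](methoxy)methylidene}-N1,N4-dimethoxy-N1,N4-dimethylbutanediamide; 10 2,2-dimethyl-6-(2-oxopropyl)-4H-1,3-dioxin-4-one (3 equiv)
Product: 11 (5E)-5-{[4-(benzyloxy)phenyl]methylidene}-6-{[4-(benzyloxy)phenyl](methoxy)methylidene}-1,10-bis(2,2-dimethyl-4-oxo-4H-1,3-dioxin-6-yl)decane-2,4,7,9-tetrone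
Conditions: 10, LiN(i-Pr)2 (2 equiv per 10), THF, −78 °C; then 8, −78 → −20 °C; AcOH, −78 °C; pH 5 phosphate buffer
Reagents that add atoms: none
Why: Acylation of the terminal carbon of the keto-dioxinone dianion by Weinreb amides (Weinreb ketone synthesis), run in two directions. 8 has no enolisable hydrogen, and the chelated tetrahedral adducts keep both new 1,3-diketones masked until the quench. The buffered work-up and brief chromatography on neutral silica protect the enol ether.

Step 7
Reactants: 11 (5E)-5-{[4-(benzyloxy)phenyl]methylidene}-6-{[4-(benzyloxy)phenyl](methoxy)methylidene}-1,10-bis(2,2-dimethyl-4-oxo-4H-1,3-dioxin-6-yl)decane-2,4,7,9-tetrone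
Product: 12 dimethyl (8E)-8-{[4-(benzyloxy)phenyl]methylidene}-9-{[4-(benzyloxy)phenyl](methoxy)methylidene}-3,5,7,10,12,14-hexaoxohexadecanedioate
Conditions: MeOH–PhMe (1:4), 100 °C, sealed tube, 1 h; concentrated below 30 °C and used at once
Reagents that add atoms: methanol, CO
Why: Thermal retro-[4+2] fragmentation of each dioxinone releases acetone and an acylketene, which the large excess of methanol captures as the methyl β-keto ester (acylketene trapping). The medium is neutral, so the enol ether and the enone are not touched; 12 is a mixture of keto–enol tautomers and is not purified.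

Step 8
Reactants: 12 dimethyl (8E)-8-{[4-(benzyloxy)phenyl]methylidene}-9-{[4-(benzyloxy)phenyl](methoxy)methylidene}-3,5,7,10,12,14-hexaoxohexadecanedioate
Product: 14 (2E)-3-[4-(benzyloxy)phenyl]-2-{2-[4-(benzyloxy)phenyl]-5,7-dihydroxy-4-oxo-4H-chromen-3-yl}-1-(2,4,6-trihydroxyphenyl)prop-2-en-1-one, via bis(acylphloroglucinol) enol ether 13 (not isolated)
Conditions: Mg(OMe)2 (10 equiv), degassed MeOH, Ar, 25 → 50 °C; then poured into 1 M HCl (aq), 0 °C, EtOAc
Reagents that add atoms: none
Why: Proposed new method: a twofold biomimetic Claisen (Dieckmann-type) folding followed in the same flask by pyranone closure; the closest known reaction type is the Mg(OMe)2-mediated Claisen cyclisation of a single 3,5,7-triketo ester to an acylphloroglucinol. Mg(OMe)2 turns each arm into a magnesium-chelated polyenolate, and the carbanion at C4a (or C4a''), the central carbon of the chelated 1,3-diketonate, attacks the terminal ester carbon; methoxide leaves and the cyclohexanetrione enolises, so rings A and A'' each close by 6-exo-trig C-acylation and give 13. In 13 one ortho oxygen of ring A'' chelates magnesium together with the C4'' carbonyl and the other is thereby turned toward C2'', where it adds to the β-methoxy enone (6-endo-trig oxa-conjugate addition) and expels methoxide to leave the aromatic pyranone ring C''. Claisen rather than aldol folding is expected because C4 and C4'' are flanked by the fully substituted sp2 carbons C3 and C3'' and C4'' is in addition a deactivated vinylogous ester carbonyl, which should also disfavour the five-membered aldol across the 1,4-dicarbonyl unit. Before ring A'' exists, chelation holds the enolate oxygen of that arm syn to the C4'' oxygen and away from C2'', which should delay premature 4-pyranone closure, and O-acylation to a 4-hydroxy-2-pyranone or methoxide exchange at C2'' and at the esters is reversible or degenerate in methanolic methoxide, whereas aromatisation is not. The chalcone half has no leaving group at C2, its oxa-Michael adduct can reopen, and the strongly basic medium favours the open magnesium phenolate, so it should persist until the cold acidic quench. No stereocentre is formed; the benzylidene geometry is under thermodynamic control and E is the favoured isomer.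

Step 9
Reactants: 14 (2E)-3-[4-(benzyloxy)phenyl]-2-{2-[4-(benzyloxy)phenyl]-5,7-dihydroxy-4-oxo-4H-chromen-3-yl}-1-(2,4,6-trihydroxyphenyl)prop-2-en-1-one
Product: 15 (2S,3R)-2-[4-(benzyloxy)phenyl]-3-{2-[4-(benzyloxy)phenyl]-5,7-dihydroxy-4-oxo-4H-chromen-3-yl}-5,7-dihydroxy-2,3-dihydro-4H-chromen-4-one
Conditions: N-[3,5-bis(trifluoromethyl)phenyl]thiourea of 9-amino-9-deoxy-epi-quinidine or -epi-quinine (20 mol %; pseudoenantiomer chosen for (2S,3R)-15), 2-MeTHF–PhMe (1:1), −20 °C; AcOH, then filtration through silica
Reagents that add atoms: none
Why: Organocatalytic enantioselective intramolecular oxa-Michael addition (chalcone-to-flavanone closure): the quinuclidine nitrogen deprotonates an ortho hydroxyl of ring A while the thiourea binds the C4 carbonyl, so the phenoxide is delivered to one face of C2 and 2S is set under catalyst control. C3 is set by protonation of the enol and, being α to the ketone, equilibrates under the amine to the trans (3R) isomer with both large groups equatorial. The two ortho hydroxyls of ring A are equivalent, so either closure gives 15.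

Step 10
Reactants: 15 (2S,3R)-2-[4-(benzyloxy)phenyl]-3-{2-[4-(benzyloxy)phenyl]-5,7-dihydroxy-4-oxo-4H-chromen-3-yl}-5,7-dihydroxy-2,3-dihydro-4H-chromen-4-one
Product: 16 (2S,3R)-5,7-dihydroxy-3-[5,7-dihydroxy-2-(4-hydroxyphenyl)-4-oxo-4H-chromen-3-yl]-2-(4-hydroxyphenyl)-2,3-dihydro-4H-chromen-4-one
Conditions: H2 (1 atm), Pd/C (10 %), EtOAc–MeOH (1:1), rt
Reagents that add atoms: none
Why: Hydrogenolysis of the two aryl benzyl ethers; at atmospheric pressure and stopped when 15 is consumed, the benzylic C2–O1 bond, the hydrogen-bonded C4 ketone and the tetrasubstituted C2''=C3'' bond should remain. The neutral medium leaves C2 and C3 unchanged.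

## Compound list

1 | dimethyl succinate | COC(=O)CCC(=O)OC | starting material
2 | 4-(benzyloxy)benzaldehyde | O=Cc1ccc(OCc2ccccc2)cc1 | starting material
3 | (3E)-4-[4-(benzyloxy)phenyl]-3-(methoxycarbonyl)but-3-enoic acid | COC(=O)/C(=C/c1ccc(OCc2ccccc2)cc1)CC(=O)O | intermediate (not isolated)
4 | (2E)-2-{[4-(benzyloxy)phenyl]methylidene}butanedioic acid | OC(=O)/C(=C/c1ccc(OCc2ccccc2)cc1)CC(=O)O | intermediate
5 | (2E)-2-{[4-(benzyloxy)phenyl]methylidene}-N1,N4-dimethoxy-N1,N4-dimethylbutanediamide | CON(C)C(=O)/C(=C/c1ccc(OCc2ccccc2)cc1)CC(=O)N(C)OC | intermediate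
6 | 4-(benzyloxy)benzoyl chloride | O=C(Cl)c1ccc(OCc2ccccc2)cc1 | starting material
7 | (3E)-2-[4-(benzyloxy)benzoyl]-3-{[4-(benzyloxy)phenyl]methylidene}-N1,N4-dimethoxy-N1,N4-dimethylbutanediamide, racemic at C2 | CON(C)C(=O)/C(=C/c1ccc(OCc2ccccc2)cc1)C(C(=O)c1ccc(OCc2ccccc2)cc1)C(=O)N(C)OC | intermediate
8 | (2E)-2-{[4-(benzyloxy)phenyl]methylidene}-3-{[4-(benzyloxy)phenyl](methoxy)methylidene}-N1,N4-dimethoxy-N1,N4-dimethylbutanediamide, enol ether geometry not defined | CON(C)C(=O)/C(=C/c1ccc(OCc2ccccc2)cc1)C(=C(OC)c1ccc(OCc2ccccc2)cc1)C(=O)N(C)OC | intermediate
9 | 2,2,6-trimethyl-4H-1,3-dioxin-4-one | CC1=CC(=O)OC(C)(C)O1 | starting material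
10 | 2,2-dimethyl-6-(2-oxopropyl)-4H-1,3-dioxin-4-one | CC(=O)CC1=CC(=O)OC(C)(C)O1 | intermediate
11 | (5E)-5-{[4-(benzyloxy)phenyl]methylidene}-6-{[4-(benzyloxy)phenyl](methoxy)methylidene}-1,10-bis(2,2-dimethyl-4-oxo-4H-1,3-dioxin-6-yl)decane-2,4,7,9-tetrone | CC1(C)OC(=O)C=C(CC(=O)CC(=O)/C(=C/c2ccc(OCc3ccccc3)cc2)C(=C(OC)c2ccc(OCc3ccccc3)cc2)C(=O)CC(=O)CC2=CC(=O)OC(C)(C)O2)O1 | intermediate
12 | dimethyl (8E)-8-{[4-(benzyloxy)phenyl]methylidene}-9-{[4-(benzyloxy)phenyl](methoxy)methylidene}-3,5,7,10,12,14-hexaoxohexadecanedioate | COC(=O)CC(=O)CC(=O)CC(=O)/C(=C/c1ccc(OCc2ccccc2)cc1)C(=C(OC)c1ccc(OCc2ccccc2)cc1)C(=O)CC(=O)CC(=O)CC(=O)OC | intermediate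
13 | (2E)-2-{[4-(benzyloxy)phenyl]methylidene}-3-{[4-(benzyloxy)phenyl](methoxy)methylidene}-1,4-bis(2,4,6-trihydroxyphenyl)butane-1,4-dione | O=C(c1c(O)cc(O)cc1O)/C(=C/c1ccc(OCc2ccccc2)cc1)C(=C(OC)c1ccc(OCc2ccccc2)cc1)C(=O)c1c(O)cc(O)cc1O | intermediate (not isolated)
14 | (2E)-3-[4-(benzyloxy)phenyl]-2-{2-[4-(benzyloxy)phenyl]-5,7-dihydroxy-4-oxo-4H-chromen-3-yl}-1-(2,4,6-trihydroxyphenyl)prop-2-en-1-one | O=C(c1c(O)cc(O)cc1O)/C(=C/c1ccc(OCc2ccccc2)cc1)c1c(-c2ccc(OCc3ccccc3)cc2)oc2cc(O)cc(O)c2c1=O | intermediate
15 | (2S,3R)-2-[4-(benzyloxy)phenyl]-3-{2-[4-(benzyloxy)phenyl]-5,7-dihydroxy-4-oxo-4H-chromen-3-yl}-5,7-dihydroxy-2,3-dihydro-4H-chromen-4-one | O=C1c2c(O)cc(O)cc2O[C@H](c2ccc(OCc3ccccc3)cc2)[C@H]1c1c(-c2ccc(OCc3ccccc3)cc2)oc2cc(O)cc(O)c2c1=O | intermediate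
16 | (2S,3R)-5,7-dihydroxy-3-[5,7-dihydroxy-2-(4-hydroxyphenyl)-4-oxo-4H-chromen-3-yl]-2-(4-hydroxyphenyl)-2,3-dihydro-4H-chromen-4-one | O=C1c2c(O)cc(O)cc2O[C@H](c2ccc(O)cc2)[C@H]1c1c(-c2ccc(O)cc2)oc2cc(O)cc(O)c2c1=O | target

## Step count and least certain steps

Total: 10 steps. Longest linear sequence: 9 steps (steps 1 to 4 and 6 to 10); step 5 is a one-step branch.

Step 8 (key step, proposed new method). The most likely failure is folding of one or both arms in the wrong mode. This could be aldol attack on C4 or C4'', aldol across the 1,4-dicarbonyl unit, lactonisation, or premature oxygen closure onto C2''. Uncontrolled closure of the chalcone half during the quench is a further risk. The cause is that six enolisable positions and four electrophilic carbons compete in one molecule, and the directing role of magnesium chelation is an argument, not an established behaviour. The fallback uses known chemistry and brings the two A rings in as preformed arenes. It sets out from 8. 1,3,5-Tris(methoxymethoxy)benzene F1 (from phloroglucinol, chloromethyl methyl ether and i-Pr2NEt) is lithiated at C2 with n-BuLi in THF and added to both Weinreb amides of 8. This gives (2E)-2-{[4-(benzyloxy)phenyl]methylidene}-3-{[4-(benzyloxy)phenyl](methoxy)methylidene}-1,4-bis[2,4,6-tris(methoxymethoxy)phenyl]butane-1,4-dione F2. Brief treatment with HCl in MeOH removes the six acetals, and the freed ortho phenol of ring A'' closes the pyranone by acid-mediated addition–elimination at C2''. The route is rejoined at 14.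

Step 6. The most likely failure is incomplete or misdirected acylation. Both amide carbonyls are hindered, and the one that becomes C4'' is deactivated by the β-methoxy group, so the dianion may decompose or add in conjugate fashion before it acylates. The fallback changes the electrophile class and sets out from 8. Reduction of both amides with (i-Bu)2AlH at −78 °C gives (2E)-2-{[4-(benzyloxy)phenyl]methylidene}-3-{[4-(benzyloxy)phenyl](methoxy)methylidene}butanedial F3. Aldol addition of the dianion of 10 gives (5E)-5-{[4-(benzyloxy)phenyl]methylidene}-6-{[4-(benzyloxy)phenyl](methoxy)methylidene}-1,10-bis(2,2-dimethyl-4-oxo-4H-1,3-dioxin-6-yl)-4,7-dihydroxydecane-2,9-dione F4 as a mixture of diastereomers. Oxidation with Dess–Martin periodinane buffered with NaHCO3 returns to the route at 11.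

Step 9. The most likely failure is erosion of enantioselectivity. Three causes are foreseeable: uncatalysed closure of the free trihydroxyphenyl ketone, binding of the basic catalyst by the acidic para hydroxyls, and reversible ring opening of the product under the amine. The fallback replaces asymmetric catalysis by resolution and sets out from 14. Closure with NaOAc in EtOH gives the trans racemate, which is separated on a chiral stationary phase into 15 and its (2R,3S) enantiomer F5. F5 is racemised through base-mediated ring opening and reclosure and then resolved again. The route is rejoined at 15.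

Step 7. The most likely failure is loss of material by thermal side reactions. The acylketene may be captured by an enol oxygen of its own arm instead of methanol, or an arm enol may close onto the methoxy enone at 100 °C. The fallback avoids the dioxinone and the heating and sets out from 8. The trianion of methyl 3,5-dioxohexanoate (COC(=O)CC(=O)CC(C)=O, LiN(i-Pr)2, 3 equiv per keto ester) is added to both Weinreb amides at −78 °C, followed by a buffered quench. This returns directly to the route at 12 with no new compound. It is not the first choice because 12 would then be formed in strongly basic solution and could not be purified at the stage of 11.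

Step 4. The most likely failure is methylation at carbon (C3'' or the benzylic end of the extended enolate) in place of oxygen, together with scrambling of the benzylidene geometry through the delocalised anion. The fallback avoids an ambident anion and sets out from 7. Acid-catalysed enol ether formation with HC(OMe)3 and catalytic TsOH in MeOH at 50 °C proceeds through the oxocarbenium ion and returns to the route at 8 with no new compound.

## Further compounds

F1 | step 8 | 1,3,5-tris(methoxymethoxy)benzene | COCOc1cc(OCOC)cc(OCOC)c1
F2 | step 8 | (2E)-2-{[4-(benzyloxy)phenyl]methylidene}-3-{[4-(benzyloxy)phenyl](methoxy)methylidene}-1,4-bis[2,4,6-tris(methoxymethoxy)phenyl]butane-1,4-dione | COCOc1cc(OCOC)c(C(=O)/C(=C/c2ccc(OCc3ccccc3)cc2)C(=C(OC)c2ccc(OCc3ccccc3)cc2)C(=O)c2c(OCOC)cc(OCOC)cc2OCOC)c(OCOC)c1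
F3 | step 6 | (2E)-2-{[4-(benzyloxy)phenyl]methylidene}-3-{[4-(benzyloxy)phenyl](methoxy)methylidene}butanedial | O=C/C(=C/c1ccc(OCc2ccccc2)cc1)C(C=O)=C(OC)c1ccc(OCc2ccccc2)cc1
F4 | step 6 | (5E)-5-{[4-(benzyloxy)phenyl]methylidene}-6-{[4-(benzyloxy)phenyl](methoxy)methylidene}-1,10-bis(2,2-dimethyl-4-oxo-4H-1,3-dioxin-6-yl)-4,7-dihydroxydecane-2,9-dione, mixture of diastereomers | CC1(C)OC(=O)C=C(CC(=O)CC(O)/C(=C/c2ccc(OCc3ccccc3)cc2)C(=C(OC)c2ccc(OCc3ccccc3)cc2)C(O)CC(=O)CC2=CC(=O)OC(C)(C)O2)O1
F5 | step 9 | (2R,3S)-2-[4-(benzyloxy)phenyl]-3-{2-[4-(benzyloxy)phenyl]-5,7-dihydroxy-4-oxo-4H-chromen-3-yl}-5,7-dihydroxy-2,3-dihydro-4H-chromen-4-one | O=C1c2c(O)cc(O)cc2O[C@@H](c2ccc(OCc3ccccc3)cc2)[C@@H]1c1c(-c2ccc(OCc3ccccc3)cc2)oc2cc(O)cc(O)c2c1=O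
F0 | step 7 | none | none
F0 | step 4 | none | none
A1 | alternative 1 | 4,6-bis(benzyloxy)-2-({1-[4-(benzyloxy)phenyl]-3-[4-(benzyloxy)benzoyl]-4-[2,4-bis(benzyloxy)-6-(methoxymethoxy)phenyl]-4-oxobut-2-en-1-yl}oxy)benzaldehyde, racemic, alkene geometry not defined | O=Cc1c(OCc2ccccc2)cc(OCc2ccccc2)cc1OC(c1ccc(OCc2ccccc2)cc1)C=C(C(=O)c1ccc(OCc2ccccc2)cc1)C(=O)c1c(OCOC)cc(OCc2ccccc2)cc1OCc1ccccc1
A2 | alternative 1 | (2S,3R)-5,7-bis(benzyloxy)-2-[4-(benzyloxy)phenyl]-3-{1-[4-(benzyloxy)phenyl]-3-[2,4-bis(benzyloxy)-6-(methoxymethoxy)phenyl]-1,3-dioxopropan-2-yl}chroman-4-one, diketone methine not defined | O=C1c2c(OCc3ccccc3)cc(OCc3ccccc3)cc2O[C@H](c2ccc(OCc3ccccc3)cc2)[C@H]1C(C(=O)c1ccc(OCc2ccccc2)cc1)C(=O)c1c(OCOC)cc(OCc2ccccc2)cc1OCc1ccccc1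
A3 | alternative 2 | 1,4-bis{2,4-bis(benzyloxy)-6-[4-(benzyloxy)benzoyloxy]phenyl}butane-1,4-dione | O=C(CCC(=O)c1c(OCc2ccccc2)cc(OCc2ccccc2)cc1OC(=O)c1ccc(OCc2ccccc2)cc1)c1c(OCc2ccccc2)cc(OCc2ccccc2)cc1OC(=O)c1ccc(OCc2ccccc2)cc1
A4 | alternative 2 | 5,5'',7,7''-tetrakis(benzyloxy)-2,2''-bis[4-(benzyloxy)phenyl]-3,3''-bi(4H-chromen-4-one) | O=c1c(-c2c(-c3ccc(OCc4ccccc4)cc3)oc3cc(OCc4ccccc4)cc(OCc4ccccc4)c3c2=O)c(-c2ccc(OCc3ccccc3)cc2)oc2cc(OCc3ccccc3)cc(OCc3ccccc3)c12
A5 | alternative 3 | (E)-1-[2,4-bis(benzyloxy)-6-hydroxyphenyl]-3-[4-(benzyloxy)phenyl]-2-{5,7-bis(benzyloxy)-2-[4-(benzyloxy)phenyl]-4-oxo-4H-chromen-3-yl}prop-2-en-1-one | O=C(c1c(O)cc(OCc2ccccc2)cc1OCc1ccccc1)/C(=C/c1ccc(OCc2ccccc2)cc1)c1c(-c2ccc(OCc3ccccc3)cc2)oc2cc(OCc3ccccc3)cc(OCc3ccccc3)c2c1=O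
A6 | alternative 3 | (2S,3R)-5,7-bis(benzyloxy)-2-[4-(benzyloxy)phenyl]-3-{5,7-bis(benzyloxy)-2-[4-(benzyloxy)phenyl]-4-oxo-4H-chromen-3-yl}-2,3-dihydro-4H-chromen-4-one | O=C1c2c(OCc3ccccc3)cc(OCc3ccccc3)cc2O[C@H](c2ccc(OCc3ccccc3)cc2)[C@H]1c1c(-c2ccc(OCc3ccccc3)cc2)oc2cc(OCc3ccccc3)cc(OCc3ccccc3)c2c1=O
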